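Count how much acid your flask can take up before you count anything else.

electrophile 0.17 M; free base 0.0510 M; protonated nucleophile 0.306 M; scavenger 0.0510 M; time 40 h

    electrophile + nucleophile → acid set free + target (k1 = 2.56 L mol⁻¹ h⁻¹)
    nucleophile + acid set free ⇌ protonated nucleophile, settled at all times (K2 = 74500 L mol⁻¹)
    acid set free + free base ⇌ salt of the base, settled at all times (K3 = 6.18 × 10⁵ L mol⁻¹)
    electrophile + target → side product (k4 = 40.6 L mol⁻¹ h⁻¹)
    nucleophile + acid set free ⇌ idle adduct, settled at all times (K5 = 1.3 L mol⁻¹)
    acid set free + scavenger → scavenged by-product (k6 = 711 L mol⁻¹ h⁻¹)

- percentages count the electrophile that a species holds: one side product counts as two
- acid set free is meant together with its idle adduct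
- run time (flask): 40 h

* part of the electrophile that has reacted at 40 h
* share of free nucleophile in free nucleophile and protonated nucleophile together, at 40 h

**Acid budget.** Each coupling takes one free nucleophile and sets one acid free, so it spends two units of the capacity supplied by free base and scavenger. The rate constant of step 4 is larger than that of step 1 by a selectivity factor of 15.9, so I let each target take a second electrophile. Two units then go with two electrophile, and the part reacted climbs to the acid budget, the charges of free base and scavenger as a fraction of the electrophile charge: 60.0%.

**Turning settings.** By hand, free base and scavenger raise the budget equally, more electrophile shrinks it, and protonated nucleophile does not enter it.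

**Second round.** Past the budget, acid stays free and holds the nucleophile at protonated nucleophile over K2 times acid. Put the first answer back in: with the budget used, two units still go with two electrophile, so in my reckoning the part reacted rises by the free acid as a fraction of the electrophile charge, which grows as the root of time and comes to 5.74% over the whole run. Going round once more with less electrophile gives 5.32%. Counting the whole run as past the budget overstates this, so I commit to a part reacted between 60.0% and 65.3%, and to a share of free nucleophile above 0.149%.

**The forecast.** It gives a point where I give a range: 63.5% and 0.206%, on the grounds that “free acid builds up and throttles the reaction”.

**The result.** The flask gives 63.5% reacted and a share of free nucleophile of 0.204%; the part reacted stands 3.5 percentage points past the budget and under my upper end. Moved alone up or down by one same factor, the settings tried shift the part reacted at most by these amounts, the strongest first: electrophile (16 points), then free base (8.1 points), then scavenger (8 points), then time (1 points), then protonated nucleophile (0.78 points).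

**Second flask.** In the neighbour flask with 0.020 M of scavenger, the budget is 41.8%. The two rounds give 7.14%, then 6.69%, so I reckon the part reacted at up to 48.5%. That neighbour flask computes to 47.1% reacted, more than its budget.

The numbers belong to no real substance.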